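## Retrosynthetic overview

1. Endgame: the acetate-bearing carbon C10 is traced back to a ketone (equatorial methyl addition) and the C3 ketone to its alcohol. This gives a C29 hydroxy ketone that already holds both bicycles.
2. Key disconnection: the bridge bond C12–C11 is cut together with C11–C6 and O–C2. The whole right-hand bicycle unravels to an acyclic α-diazo ketone diepoxide made from (E)-geranylacetone, and the left half becomes a B-alkylborane made from its vinyl derivative.
3. Enabling feature: in the right-hand cyclohexane ring, the bridge-bearing CH (C11) lies between O-bearing C10 (a latent ketone) and quaternary C6. C6–C7(O) and C2(O)–C3(O) of the fused oxepane ring are 1,5-related C–O pairs with tertiary C6 and C2. C11 can therefore be a diazo carbon that first accepts C12 from boron and then, as an enolate carbon, attacks C6 of a diepoxide.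
4. Left half: an allylsilane-terminated diepoxide cascade, whose substrate is built from geranyl bromide and methyl acetoacetate. The ester is then converted into a vinyl group.
5. Ring order: left oxepane, then left cyclohexane (step 5); right oxepane, then right cyclohexane (step 12).

Key step: step 12

Locants (squalene-type, same in each half; primes mark the methylidene half): C2 = CMe2, C3 = carbinol/ketone carbon, C6 = quaternary ring-fusion carbon, C7 = O-bearing ring-fusion CH, C10 = ring carbon bearing =CH2 or Me/OAc, C11 = ring CH bearing the bridge, C12 = bridge CH2.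

Assumption: isomerically pure (E)-geranylacetone and the L-series epoxidation ketone (used only as catalyst, otherwise made from L-sorbose) are purchased. The all-(S) epoxides that the target needs call for this enantiomer of the usual D-fructose-derived ketone.

## Route

Step 1
Reactants: 1 methyl acetoacetate; 2 geranyl bromide
Product: 3 methyl (6E)-7,11-dimethyl-3-oxododeca-6,10-dienoate
Conditions: NaH, THF, 0 °C; n-BuLi, 0 °C; then 2, 0 °C → rt; aq. HCl quench
Reagents that add atoms: none
Why: γ-Alkylation of the acetoacetate dianion: the more reactive terminal carbanion displaces the primary allylic bromide by SN2, so the E-alkene of 2 is carried over unchanged.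

Step 2
Reactants: 3 β-keto ester
Product: 4 methyl (2Z,6E)-3-(diethoxyphosphoryloxy)-7,11-dimethyldodeca-2,6,10-trienoate
Conditions: NaH, Et2O, 0 °C; (EtO)2P(O)Cl, 0 °C → rt
Reagents that add atoms: diethyl chlorophosphate, CCOP(=O)(Cl)OCC
Why: O-Phosphorylation of the sodium-chelated enolate in a weakly polar ether holds the enol oxygen cis to the ester, which should give the Z-enol phosphate.

Step 3
Reactants: 4 Z-enol phosphate
Product: 5 methyl (2Z,6E)-7,11-dimethyl-3-(trimethylsilylmethyl)dodeca-2,6,10-trienoate
Conditions: Me3SiCH2MgCl, Ni(acac)2 (5 mol %), THF, 0 °C → rt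
Reagents that add atoms: (trimethylsilyl)methylmagnesium chloride, C[Si](C)(C)C[Mg]Cl
Why: Nickel-catalysed Kumada-type cross-coupling of an enol phosphate proceeds with retention of alkene geometry, so the silylmethyl group ends cis to the ester and the chain trans to it.

Step 4
Reactants: 5 allylsilane triene
Product: 6 methyl (2Z)-5-[(2S,3S)-3-{2-[(2S)-3,3-dimethyloxiran-2-yl]ethyl}-3-methyloxiran-2-yl]-3-(trimethylsilylmethyl)pent-2-enoate
Conditions: 1,2:4,5-di-O-isopropylidene-β-L-erythro-2,3-hexodiulo-2,6-pyranose (0.6 equiv), KHSO5 (as 2KHSO5·KHSO4·K2SO4), K2CO3, Bu4NHSO4, MeCN–CH2(OMe)2–aq. Na2B4O7 buffer, 0 °C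
Reagents that add atoms: potassium peroxymonosulfate, [K+].[O-]S(=O)(=O)OO
Why: Shi asymmetric epoxidation: the chiral dioxirane formed in situ attacks only the two electron-rich trisubstituted alkenes (the silylmethyl enoate is electron-poor) through a spiro transition state, and the L-series ketone should give the (S)- and (S,S)-epoxides, which fixes C3', C6' and C7'.

Step 5
Reactants: 6 diepoxy allylsilane
Product: 8 methyl (3S,5aS,6R,9aS)-3-hydroxy-2,2,5a-trimethyl-7-methylidenedecahydro-1-benzoxepine-6-carboxylate, via trimethylsilyl ether 7 (not isolated)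
Conditions: Me3SiOTf (20 mol %), 2,6-di-tert-butyl-4-methylpyridine, CH2Cl2, −78 °C; then citric acid, MeOH, 0 °C
Reagents that add atoms: none
Why: Lewis-acid-initiated endo-selective oxa-/carbacyclisation cascade of a 1,5-diepoxide ended by an allylsilane (SE2'): the silylated terminal epoxide is opened at tertiary C2' by the inner epoxide oxygen, the epoxonium ion is opened with inversion at tertiary C6' by C11' in a chair-like array (trans fusion; the ester, trans to C9' in the Z-alkene, becomes equatorial), loss of the silyl group gives the methylidene and regenerates Me3SiOTf, and mild methanolysis frees the C3' hydroxyl.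

Step 6
Reactants: 8 hydroxy ester
Product: 9 methyl (3S,5aS,6R,9aS)-3-(tert-butyldimethylsilyloxy)-2,2,5a-trimethyl-7-methylidenedecahydro-1-benzoxepine-6-carboxylate
Conditions: t-BuMe2SiOTf, 2,6-lutidine, CH2Cl2, 0 °C
Reagents that add atoms: tert-butyldimethylsilyl triflate, CC(C)(C)[Si](C)(C)OS(=O)(=O)C(F)(F)F
Why: Standard silylation of a hindered secondary alcohol with a silyl triflate, which marks the C3' oxygen so that it stays an alcohol when the C3 oxygen of the other half is oxidised later.

Step 7
Reactants: 9 silyl ether ester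
Product: 10 [(3S,5aS,6R,9aS)-3-(tert-butyldimethylsilyloxy)-2,2,5a-trimethyl-7-methylidenedecahydro-1-benzoxepin-6-yl]methanol
Conditions: i-Bu2AlH, CH2Cl2, −78 → 0 °C; aq. potassium sodium tartrate
Reagents that add atoms: none
Why: Hydride reduction of the ester to the primary alcohol, which leaves the alkene, the silyl ether and the C11' centre untouched.

Step 8
Reactants: 10 primary alcohol
Product: 11 (3S,5aS,6R,9aS)-3-(tert-butyldimethylsilyloxy)-2,2,5a-trimethyl-7-methylidenedecahydro-1-benzoxepine-6-carbaldehyde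
Conditions: Dess–Martin periodinane, pyridine, CH2Cl2, 0 °C → rt
Reagents that add atoms: none
Why: Dess–Martin oxidation under buffered, non-basic conditions should give the β,γ-unsaturated aldehyde without epimerisation at C11' or migration of the alkene.

Step 9
Reactants: 11 aldehyde
Product: 12 tert-butyl{[(3S,5aS,6R,9aS)-6-ethenyl-2,2,5a-trimethyl-7-methylidenedecahydro-1-benzoxepin-3-yl]oxy}dimethylsilane
Conditions: Ph3PCH3Br, KN(SiMe3)2, THF, 0 °C; then 11, −78 → 0 °C
Reagents that add atoms: methyltriphenylphosphonium bromide, C[P+](c1ccccc1)(c1ccccc1)c1ccccc1.[Br-]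
Why: Wittig methylenation with the non-stabilised ylide at low temperature should convert the hindered aldehyde into the vinyl group faster than it is enolised.

Step 10
Reactants: 13 (E)-geranylacetone
Product: 14 4-[(2S,3S)-3-{2-[(2S)-3,3-dimethyloxiran-2-yl]ethyl}-3-methyloxiran-2-yl]butan-2-one
Conditions: 1,2:4,5-di-O-isopropylidene-β-L-erythro-2,3-hexodiulo-2,6-pyranose (0.6 equiv), KHSO5 (as 2KHSO5·KHSO4·K2SO4), K2CO3, Bu4NHSO4, MeCN–CH2(OMe)2–aq. Na2B4O7 buffer, 0 °C
Reagents that add atoms: potassium peroxymonosulfate, [K+].[O-]S(=O)(=O)OO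
Why: Shi asymmetric epoxidation of both trisubstituted alkenes with the same catalyst sense as in step 4 should give the (3S,6S,7S)-diepoxide, which fixes C3 and C7 and pre-sets C6.

Step 11
Reactants: 14 diepoxy ketone
Product: 16 1-diazo-4-[(2S,3S)-3-{2-[(2S)-3,3-dimethyloxiran-2-yl]ethyl}-3-methyloxiran-2-yl]butan-2-one, via trifluoroacetyl diketone 15 (not isolated)
Conditions: LiN(SiMe3)2, THF, −78 °C; CF3CO2CH2CF3; aq. NH4Cl wash; then MeSO2N3, Et3N, H2O, MeCN, rt
Reagents that add atoms: 2,2,2-trifluoroethyl trifluoroacetate, O=C(OCC(F)(F)F)C(F)(F)F (its CF3CO group is carried only by 15); methanesulfonyl azide, CS(=O)(=O)N=[N+]=[N-]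
Why: Deacylative (detrifluoroacetylative) Regitz diazo transfer: the kinetic enolate at the methyl group is trifluoroacetylated, the activated methylene of 15 takes N2 from the sulfonyl azide, and the trifluoroacetyl group leaves on the sulfonamide, all under conditions that epoxides tolerate.

Step 12
Reactants: 12 vinyl bicycle (left half); 16 diazo ketone diepoxide
Product: 20 C29 hydroxy ketone (both bicycles in place; C10 ketone; free 3-OH; 3'-O-silyl), via alkyldicyclohexylborane 17 (not isolated), via enol borinate 18 (not isolated), via cyclised borinate ester 19 (not isolated)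
Conditions: 12, (c-C6H11)2BH, THF, 0 °C → rt; 16, THF, 0 °C → rt (−N2); solvent switch to CH2Cl2; 2,6-di-tert-butyl-4-methylpyridine, (c-C6H11)2BOTf (20 mol %), −78 °C; then K2CO3, MeOH, rt
Reagents that add atoms: dicyclohexylborane, B(C1CCCCC1)C1CCCCC1 (boron and cyclohexyl groups are carried only by 17–19)
Why: Proposed new method: (c-C6H11)2BH adds only to the monosubstituted vinyl group of 12 (this hindered dialkylborane is far slower with the 1,1-disubstituted methylidene) to give 17, whose boron is then attacked by the nucleophilic diazo carbon C11 of 16; loss of N2 drives a 1,2-shift of the primary carbon C12 from boron to C11 (the secondary cyclohexyl groups are expected to stay behind as spectator ligands), so the C11–C12 bond is made while C11 is still an unhindered CH, and the boron shift from carbon to oxygen leaves the C10=C11 enol borinate 18 with a regiochemistry that deprotonation of the ketone could not give. Catalytic (c-C6H11)2BOTf then activates the terminal epoxide, the oxygen of the C6–C7 epoxide opens it at tertiary C2 (endo mode, bridged epoxonium ion, in the end a formal 7-endo-tet closure of the oxepane), and C11 of 18 opens the epoxonium ion at tertiary C6 (6-endo-tet, enol-endo, chair-like) to close the cyclohexanone and to release (c-C6H11)2BOTf as chain carrier, so that boron ends on the C3 oxygen in 19. The closest known reaction types are the alkylation of α-diazo ketones with trialkylboranes (Hooz reaction), whose enol borinates are known to be intercepted by iminium salts, aldehydes and N-halosuccinimides, and the silyl-triflate-promoted oxa-/carbacyclisation cascades of 1,5-diepoxides that end on enol silanes; new are the mixed borane with a complex migrating group and the enol borinate as cascade terminator in the same flask. C3 and C7 keep their C–O bonds and so the configuration from step 10, quaternary C6 is set by stereospecific inversion at the epoxide carbon (E-derived epoxide, hence methyl anti to H-7 and a trans ring fusion), and C11 is set under thermodynamic control because K2CO3/MeOH cleaves the borinate and equilibrates the α-carbon to the equatorial side chain, so the enolate geometry is immaterial. The step needs endo regioselectivity in both openings, which the methyl groups on C2 and C6 secure by localising positive charge there, and it needs the methylidene and silyl ether of the left half to stay passive, which −78 °C, the hindered pyridine base and the proximity and higher nucleophilicity of the enol borinate secure.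

Step 13
Reactants: 20 hydroxy ketone
Product: 21 C30 diol (3-OH secondary; axial 10-OH tertiary, 10R)
Conditions: MeLi, CeCl3, THF, −78 °C; aq. NH4Cl
Reagents that add atoms: methyllithium, [Li]C
Why: Organocerium 1,2-addition (weakly basic, so enolisation is suppressed): the axial β-trajectory is blocked by the syn-axial C6 methyl group, so methyl should enter equatorially from the α-face and give the axial (10R)-alcohol, cis to the C6 methyl group and to the side chain.

Step 14
Reactants: 21 diol
Product: 22 3-keto 10-ol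
Conditions: Dess–Martin periodinane, pyridine, CH2Cl2, rt
Reagents that add atoms: none
Why: Dess–Martin oxidation takes the only free secondary alcohol (C3) to the ketone, since the tertiary C10 alcohol cannot be oxidised and the C3' oxygen is silylated.

Step 15
Reactants: 22 keto alcohol
Product: 23 3'-O-silyl ether of the target (10-acetate)
Conditions: Ac2O, DMAP, Et3N, toluene, 60 °C
Reagents that add atoms: acetic anhydride, CC(=O)OC(C)=O
Why: DMAP-catalysed acyl transfer (Steglich-type acylation) under forcing but non-acidic conditions should esterify the only free hydroxyl group without ionising the tertiary centre.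

Step 16
Reactants: 23 silyl ether acetate
Product: 24 target CNP0148623.1
Conditions: HF·pyridine, THF, 0 °C → rt
Reagents that add atoms: none
Why: Fluoride-driven cleavage of the silyl ether (strong Si–F bond) under mild buffered conditions should leave the tertiary acetate, the ketone and the methylidene intact.

## Compound list

1 | methyl acetoacetate | COC(=O)CC(C)=O | starting material
2 | geranyl bromide, (2E)-1-bromo-3,7-dimethylocta-2,6-diene | CC(C)=CCC/C(C)=C/CBr | starting material
3 | methyl (6E)-7,11-dimethyl-3-oxododeca-6,10-dienoate | COC(=O)CC(=O)CC/C=C(\C)CCC=C(C)C | intermediate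
4 | methyl (2Z,6E)-3-(diethoxyphosphoryloxy)-7,11-dimethyldodeca-2,6,10-trienoate | COC(=O)/C=C(\OP(=O)(OCC)OCC)CC/C=C(\C)CCC=C(C)C | intermediate
5 | methyl (2Z,6E)-7,11-dimethyl-3-(trimethylsilylmethyl)dodeca-2,6,10-trienoate | COC(=O)/C=C(\C[Si](C)(C)C)CC/C=C(\C)CCC=C(C)C | intermediate
6 | (3'S,6'S,7'S)-diepoxide of 5 | COC(=O)/C=C(\C[Si](C)(C)C)CC[C@@H]1O[C@@]1(C)CC[C@@H]1OC1(C)C | intermediate
7 | 3-O-trimethylsilyl ether of 8 (not isolated) | C=C1CC[C@@H]2OC(C)(C)[C@@H](O[Si](C)(C)C)CC[C@@]2(C)[C@@H]1C(=O)OC | intermediate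
8 | methyl (3S,5aS,6R,9aS)-3-hydroxy-2,2,5a-trimethyl-7-methylidenedecahydro-1-benzoxepine-6-carboxylate | C=C1CC[C@@H]2OC(C)(C)[C@@H](O)CC[C@@]2(C)[C@@H]1C(=O)OC | intermediate
9 | 3-O-tert-butyldimethylsilyl ether of 8 | C=C1CC[C@@H]2OC(C)(C)[C@@H](O[Si](C)(C)C(C)(C)C)CC[C@@]2(C)[C@@H]1C(=O)OC | intermediate
10 | (3S,5aS,6R,9aS)-6-hydroxymethyl bicycle, 3-O-silyl | C=C1CC[C@@H]2OC(C)(C)[C@@H](O[Si](C)(C)C(C)(C)C)CC[C@@]2(C)[C@@H]1CO | intermediate
11 | (3S,5aS,6R,9aS)-6-carbaldehyde, 3-O-silyl | C=C1CC[C@@H]2OC(C)(C)[C@@H](O[Si](C)(C)C(C)(C)C)CC[C@@]2(C)[C@@H]1C=O | intermediate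
12 | (3S,5aS,6R,9aS)-6-ethenyl bicycle, 3-O-silyl (left half) | C=C1CC[C@@H]2OC(C)(C)[C@@H](O[Si](C)(C)C(C)(C)C)CC[C@@]2(C)[C@@H]1C=C | intermediate
13 | (E)-geranylacetone, (5E)-6,10-dimethylundeca-5,9-dien-2-one | CC(=O)CC/C=C(\C)CCC=C(C)C | starting material
14 | (3S,6S,7S)-diepoxy ketone | CC(=O)CC[C@@H]1O[C@@]1(C)CC[C@@H]1OC1(C)C | intermediate
15 | 1,1,1-trifluoro-6-[diepoxy side chain as in 14]hexane-2,4-dione (not isolated) | O=C(CC(=O)C(F)(F)F)CC[C@@H]1O[C@@]1(C)CC[C@@H]1OC1(C)C | intermediate
16 | (3S,6S,7S)-diepoxy α-diazo ketone | [N-]=[N+]=CC(=O)CC[C@@H]1O[C@@]1(C)CC[C@@H]1OC1(C)C | intermediate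
17 | B-[2-(left bicycle)ethyl]dicyclohexylborane (not isolated) | C=C1CC[C@@H]2OC(C)(C)[C@@H](O[Si](C)(C)C(C)(C)C)CC[C@@]2(C)[C@@H]1CCB(C1CCCCC1)C1CCCCC1 | intermediate
18 | C10=C11 dicyclohexyl enol borinate, alkene geometry not controlled (not isolated) | C=C1CC[C@@H]2OC(C)(C)[C@@H](O[Si](C)(C)C(C)(C)C)CC[C@@]2(C)[C@@H]1CCC=C(OB(C1CCCCC1)C1CCCCC1)CC[C@@H]1O[C@@]1(C)CC[C@@H]1OC1(C)C | intermediate
19 | cyclised ketone as 3-O-dicyclohexylborinate, C11 not yet equilibrated (not isolated) | C=C1CC[C@@H]2OC(C)(C)[C@@H](O[Si](C)(C)C(C)(C)C)CC[C@@]2(C)[C@@H]1CCC1[C@]2(C)CC[C@H](OB(C3CCCCC3)C3CCCCC3)C(C)(C)O[C@H]2CCC1=O | intermediate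
20 | C29 hydroxy ketone, (3S,6S,7S,11S; 3'S,6'S,7'S,11'R) | C=C1CC[C@@H]2OC(C)(C)[C@@H](O[Si](C)(C)C(C)(C)C)CC[C@@]2(C)[C@@H]1CC[C@H]1[C@]2(C)CC[C@H](O)C(C)(C)O[C@H]2CCC1=O | intermediate
21 | C30 diol, (10R) axial tertiary alcohol | C=C1CC[C@@H]2OC(C)(C)[C@@H](O[Si](C)(C)C(C)(C)C)CC[C@@]2(C)[C@@H]1CC[C@H]1[C@]2(C)CC[C@H](O)C(C)(C)O[C@H]2CC[C@@]1(C)O | intermediate
22 | 3-keto 10-ol | C=C1CC[C@@H]2OC(C)(C)[C@@H](O[Si](C)(C)C(C)(C)C)CC[C@@]2(C)[C@@H]1CC[C@H]1[C@]2(C)CCC(=O)C(C)(C)O[C@H]2CC[C@@]1(C)O | intermediate
23 | 3-keto 10-acetate, 3'-O-silyl | C=C1CC[C@@H]2OC(C)(C)[C@@H](O[Si](C)(C)C(C)(C)C)CC[C@@]2(C)[C@@H]1CC[C@H]1[C@]2(C)CCC(=O)C(C)(C)O[C@H]2CC[C@@]1(C)OC(C)=O | intermediate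
24 | CNP0148623.1, (3'S,6'S,7'S,11'R,6S,7S,10R,11S) | C=C1CC[C@@H]2OC(C)(C)[C@@H](O)CC[C@@]2(C)[C@@H]1CC[C@H]1[C@]2(C)CCC(=O)C(C)(C)O[C@H]2CC[C@@]1(C)OC(C)=O | target

## Step count and risk assessment

Total step count: 16. Longest linear sequence: 14 (steps 1–9 and 12–16).

**Step 12 (proposed new method).**
- What may go wrong: a cyclohexyl group may migrate in place of the primary alkyl group, or the hindered borane may bind the diazo carbon too slowly. The enol borinate may also be too weak a π-nucleophile, so that the epoxonium ion collapses by hydride shift before carbon attacks.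
- The fallback makes the same bond by an aldol reaction and installs the regiodefined enol derivative by known 1,4-hydrosilylation. It sets out from 12 and 14 and comes back at 20.
- Compound 12 is hydroborated as before (17) and oxidised with NaBO3·4H2O to the primary alcohol F1, and Dess–Martin oxidation gives the aldehyde F2.
- The kinetic lithium enolate of 14 (LiN(i-Pr)2, THF, −78 °C, deprotonation at the methyl group) adds to F2 to give the aldol F3.
- Mesylation and elimination (MeSO2Cl, Et3N, then DBU) give the E-enone F4.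
- RhCl(PPh3)3-catalysed 1,4-hydrosilylation with Et3SiH gives the Z-triethylsilyl enol ether F5.
- Catalytic Et3SiOTf with 2,6-di-tert-butyl-4-methylpyridine in CH2Cl2 at −78 °C runs the known enol-silane-terminated cascade to the 3-O-triethylsilyl ketone F6.
- Pyridinium p-toluenesulfonate in MeOH removes the triethylsilyl group selectively to give 20.

**Step 5.**
- What may go wrong: the ester-deactivated allylsilane may react too slowly. The epoxonium ion could then collapse by 1,2-hydride shift or triflate capture, or the second opening could go exo.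
- The fallback changes the terminator into an electron-rich allylsilane. It sets out from 6 and comes back at 10.
- i-Bu2AlH (CH2Cl2, −78 °C) reduces the ester of 6 to the allylic alcohol F7, and Ac2O with pyridine gives the allylic acetate F8.
- Catalytic Me3SiOTf with the hindered pyridine at −78 °C gives the bicyclic trimethylsilyl ether F9, and citric acid in MeOH gives the hydroxy acetate F10.
- t-BuMe2SiOTf with 2,6-lutidine gives the silyl ether acetate F11, and K2CO3 in MeOH cleaves the primary acetate to give 10.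

**Step 15.**
- What may go wrong: acyl transfer to the axial tertiary hydroxyl, which is syn-axial to the C6 methyl group, may be very slow, and dehydration may compete on prolonged heating.
- The fallback acylates the alkoxide before the enolisable ketone is unveiled. It sets out from 21 and comes back at 23.
- Compound 21 is doubly deprotonated (n-BuLi, THF, −78 °C) and quenched with Ac2O to give the diacetate F12.
- K2CO3 in MeOH cleaves only the less hindered secondary acetate to give the hydroxy acetate F13, and Dess–Martin oxidation gives 23.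

## Further compounds

F1 | step 12 | 2-(left bicycle)ethanol, 3'-O-silyl | C=C1CC[C@@H]2OC(C)(C)[C@@H](O[Si](C)(C)C(C)(C)C)CC[C@@]2(C)[C@@H]1CCO
F2 | step 12 | 2-(left bicycle)acetaldehyde, 3'-O-silyl | C=C1CC[C@@H]2OC(C)(C)[C@@H](O[Si](C)(C)C(C)(C)C)CC[C@@]2(C)[C@@H]1CC=O
F3 | step 12 | aldol of 14 and F2 (carbinol epimers) | C=C1CC[C@@H]2OC(C)(C)[C@@H](O[Si](C)(C)C(C)(C)C)CC[C@@]2(C)[C@@H]1CC(O)CC(=O)CC[C@@H]1O[C@@]1(C)CC[C@@H]1OC1(C)C
F4 | step 12 | E-enone | C=C1CC[C@@H]2OC(C)(C)[C@@H](O[Si](C)(C)C(C)(C)C)CC[C@@]2(C)[C@@H]1C/C=C/C(=O)CC[C@@H]1O[C@@]1(C)CC[C@@H]1OC1(C)C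
F5 | step 12 | Z-triethylsilyl enol ether | C=C1CC[C@@H]2OC(C)(C)[C@@H](O[Si](C)(C)C(C)(C)C)CC[C@@]2(C)[C@@H]1CC/C=C(/CC[C@@H]1O[C@@]1(C)CC[C@@H]1OC1(C)C)O[Si](CC)(CC)CC
F6 | step 12 | 3-O-triethylsilyl ether of 20 | C=C1CC[C@@H]2OC(C)(C)[C@@H](O[Si](C)(C)C(C)(C)C)CC[C@@]2(C)[C@@H]1CC[C@H]1[C@]2(C)CC[C@H](O[Si](CC)(CC)CC)C(C)(C)O[C@H]2CCC1=O
F7 | step 5 | diepoxy Z-allylic alcohol | OC/C=C(\C[Si](C)(C)C)CC[C@@H]1O[C@@]1(C)CC[C@@H]1OC1(C)C
F8 | step 5 | diepoxy Z-allylic acetate | CC(=O)OC/C=C(\C[Si](C)(C)C)CC[C@@H]1O[C@@]1(C)CC[C@@H]1OC1(C)C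
F9 | step 5 | bicyclic acetate, 3-O-trimethylsilyl | C=C1CC[C@@H]2OC(C)(C)[C@@H](O[Si](C)(C)C)CC[C@@]2(C)[C@@H]1COC(C)=O
F10 | step 5 | bicyclic hydroxy acetate | C=C1CC[C@@H]2OC(C)(C)[C@@H](O)CC[C@@]2(C)[C@@H]1COC(C)=O
F11 | step 5 | bicyclic acetate, 3-O-tert-butyldimethylsilyl | C=C1CC[C@@H]2OC(C)(C)[C@@H](O[Si](C)(C)C(C)(C)C)CC[C@@]2(C)[C@@H]1COC(C)=O
F12 | step 15 | 3,10-diacetate | C=C1CC[C@@H]2OC(C)(C)[C@@H](O[Si](C)(C)C(C)(C)C)CC[C@@]2(C)[C@@H]1CC[C@H]1[C@]2(C)CC[C@H](OC(C)=O)C(C)(C)O[C@H]2CC[C@@]1(C)OC(C)=O
F13 | step 15 | 3-hydroxy 10-acetate | C=C1CC[C@@H]2OC(C)(C)[C@@H](O[Si](C)(C)C(C)(C)C)CC[C@@]2(C)[C@@H]1CC[C@H]1[C@]2(C)CC[C@H](O)C(C)(C)O[C@H]2CC[C@@]1(C)OC(C)=O
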